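**Retrosynthetic overview**
1. Enone Cα=Cβ bond: Claisen–Schmidt aldol condensation of the fully MOM-protected acetophenone 12 with benzaldehyde 13 (the key fragment union), with MOM removal last.
2. Acetyl group: bromination of the mirror-symmetric ring A, Br–Li exchange and Weinreb acylation, so only one regioisomer can form.
3. Diarylmethane CH2: directed ortho-lithiation of 5-methoxyresorcinol bis-MOM ether between the two OMOM groups, addition to 2-(benzyloxy)benzaldehyde, then hydrogenolysis.
4. No ring is formed: ring A (from 5-methoxyresorcinol), ring B (from 2-(benzyloxy)benzaldehyde) and the phenyl ring (from benzaldehyde) are all bought intact.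

Assumption: the target has no stereocentre, so "single enantiomer" is taken to mean the E-alkene isomer as drawn.

**Route**

Step 1
Reactants: 1 5-methoxybenzene-1,3-diol
Product: 2 1-methoxy-3,5-bis(methoxymethoxy)benzene
Conditions: NaH (2.5 equiv), MOMCl (2.4 equiv), DMF, 0 °C to rt
Reagents that add atoms: chloromethyl methyl ether (MOMCl), COCCl
Why: Williamson-type O-alkylation of the bis-phenoxide gives the bis-MOM ether, which carries the strong ortho-directing groups needed for step 2; no stereocentre is involved.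

Step 2
Reactants: 2 1-methoxy-3,5-bis(methoxymethoxy)benzene; 3 2-(benzyloxy)benzaldehyde
Product: 5 (±)-[2-(benzyloxy)phenyl][4-methoxy-2,6-bis(methoxymethoxy)phenyl]methanol, via aryllithium 4 (not isolated)
Conditions: n-BuLi (1.1 equiv), THF, 0 °C to rt, 1 h; then 3, −78 °C to rt; H2O
Reagents that add atoms: none
Why: Directed ortho-metalation takes place at the C–H flanked by the two OMOM groups (cooperative and stronger directors than OMe), and the aryllithium adds 1,2 to the aldehyde; the carbinol centre is racemic and is removed in step 3.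

Step 3
Reactants: 5 (±)-[2-(benzyloxy)phenyl][4-methoxy-2,6-bis(methoxymethoxy)phenyl]methanol
Product: 7 2-{[4-methoxy-2,6-bis(methoxymethoxy)phenyl]methyl}phenol, via debenzylated diol 6 (not isolated)
Conditions: H2 (1 atm), 10% Pd/C, EtOH/EtOAc, AcOH (cat.), rt
Reagents that add atoms: none
Why: Catalytic hydrogenolysis cleaves the benzyl ether and then the doubly benzylic C–OH bond, which is activated by the ortho-hydroxy group and the electron-rich ring A, while the MOM acetals survive and the stereocentre disappears.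

Step 4
Reactants: 7 2-{[4-methoxy-2,6-bis(methoxymethoxy)phenyl]methyl}phenol
Product: 8 5-methoxy-1,3-bis(methoxymethoxy)-2-{[2-(methoxymethoxy)phenyl]methyl}benzene
Conditions: NaH (1.2 equiv), MOMCl (1.2 equiv), DMF, 0 °C to rt
Reagents that add atoms: chloromethyl methyl ether (MOMCl), COCCl
Why: Williamson O-alkylation of the only free phenol masks ring B so that it is neither brominated in step 5 nor deprotonated in steps 6 and 7.

Step 5
Reactants: 8 5-methoxy-1,3-bis(methoxymethoxy)-2-{[2-(methoxymethoxy)phenyl]methyl}benzene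
Product: 9 2-bromo-1-methoxy-3,5-bis(methoxymethoxy)-4-{[2-(methoxymethoxy)phenyl]methyl}benzene
Conditions: NBS (1.0 equiv), MeCN, −10 to 0 °C, dark
Reagents that add atoms: N-bromosuccinimide (NBS), O=C1CCC(=O)N1Br
Why: Electrophilic aromatic bromination occurs on the trioxygenated ring A, whose two free positions are equivalent by symmetry, so a single monobromide forms; ring B with one oxygen is far less reactive.

Step 6
Reactants: 9 2-bromo-1-methoxy-3,5-bis(methoxymethoxy)-4-{[2-(methoxymethoxy)phenyl]methyl}benzene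
Product: 12 1-(6-methoxy-2,4-bis(methoxymethoxy)-3-{[2-(methoxymethoxy)phenyl]methyl}phenyl)ethan-1-one, via aryllithium 10 (not isolated), via tetrahedral lithium adduct 11 (not isolated)
Conditions: n-BuLi (1.05 equiv), THF, −78 °C, 20 min; MeC(O)N(OMe)Me (1.5 equiv), −78 to 0 °C; H2O
Reagents that add atoms: N-methoxy-N-methylacetamide, CC(=O)N(C)OC
Why: Bromine–lithium exchange at −78 °C outruns any deprotonation, and the Weinreb ketone synthesis stops at the chelated tetrahedral adduct, which gives the methyl ketone only on work-up.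

Step 7
Reactants: 12 1-(6-methoxy-2,4-bis(methoxymethoxy)-3-{[2-(methoxymethoxy)phenyl]methyl}phenyl)ethan-1-one; 13 benzaldehyde
Product: 15 (E)-1-(6-methoxy-2,4-bis(methoxymethoxy)-3-{[2-(methoxymethoxy)phenyl]methyl}phenyl)-3-phenylprop-2-en-1-one, via aldol adduct 14 (not isolated)
Conditions: KOH (5 equiv), MeOH/H2O, rt to 50 °C
Reagents that add atoms: none
Why: In this Claisen–Schmidt crossed aldol condensation only 12 can enolise and benzaldehyde is the only electrophile, and E1cB dehydration of the aldol gives the thermodynamically favoured E-enone; with every phenol masked, no deactivating phenoxide and no flavanone can form.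

Step 8
Reactants: 15 (E)-1-(6-methoxy-2,4-bis(methoxymethoxy)-3-{[2-(methoxymethoxy)phenyl]methyl}phenyl)-3-phenylprop-2-en-1-one
Product: 16 (E)-1-{2,4-dihydroxy-3-[(2-hydroxyphenyl)methyl]-6-methoxyphenyl}-3-phenylprop-2-en-1-one
Conditions: HCl (3 M in MeOH), rt, 1–3 h, stopped at full conversion
Reagents that add atoms: none
Why: Acid-catalysed acetal exchange with methanol removes the three phenolic MOM groups at room temperature, which is mild enough to leave the E-enone and the aryl methyl ether intact and to avoid oxa-Michael closure to the flavanone.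

**Compound list**
1 | 5-methoxybenzene-1,3-diol | COc1cc(O)cc(O)c1 | starting material
2 | 1-methoxy-3,5-bis(methoxymethoxy)benzene | COCOc1cc(OC)cc(OCOC)c1 | intermediate
3 | 2-(benzyloxy)benzaldehyde | O=Cc1ccccc1OCc1ccccc1 | starting material
4 | [4-methoxy-2,6-bis(methoxymethoxy)phenyl]lithium (not isolated) | [Li]c1c(OCOC)cc(OC)cc1OCOC | intermediate
5 | (±)-[2-(benzyloxy)phenyl][4-methoxy-2,6-bis(methoxymethoxy)phenyl]methanol | COCOc1cc(OC)cc(OCOC)c1C(O)c1ccccc1OCc1ccccc1 | intermediate
6 | (±)-2-{hydroxy[4-methoxy-2,6-bis(methoxymethoxy)phenyl]methyl}phenol (not isolated) | COCOc1cc(OC)cc(OCOC)c1C(O)c1ccccc1O | intermediate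
7 | 2-{[4-methoxy-2,6-bis(methoxymethoxy)phenyl]methyl}phenol | COCOc1cc(OC)cc(OCOC)c1Cc1ccccc1O | intermediate
8 | 5-methoxy-1,3-bis(methoxymethoxy)-2-{[2-(methoxymethoxy)phenyl]methyl}benzene | COCOc1ccccc1Cc1c(OCOC)cc(OC)cc1OCOC | intermediate
9 | 2-bromo-1-methoxy-3,5-bis(methoxymethoxy)-4-{[2-(methoxymethoxy)phenyl]methyl}benzene | COCOc1ccccc1Cc1c(OCOC)cc(OC)c(Br)c1OCOC | intermediate
10 | (6-methoxy-2,4-bis(methoxymethoxy)-3-{[2-(methoxymethoxy)phenyl]methyl}phenyl)lithium (not isolated) | COCOc1ccccc1Cc1c(OCOC)cc(OC)c([Li])c1OCOC | intermediate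
11 | lithium 1-[methoxy(methyl)amino]-1-(6-methoxy-2,4-bis(methoxymethoxy)-3-{[2-(methoxymethoxy)phenyl]methyl}phenyl)ethan-1-olate (not isolated) | COCOc1ccccc1Cc1c(OCOC)cc(OC)c(C(C)(O[Li])N(C)OC)c1OCOC | intermediate
12 | 1-(6-methoxy-2,4-bis(methoxymethoxy)-3-{[2-(methoxymethoxy)phenyl]methyl}phenyl)ethan-1-one | COCOc1ccccc1Cc1c(OCOC)cc(OC)c(C(C)=O)c1OCOC | intermediate
13 | benzaldehyde | O=Cc1ccccc1 | starting material
14 | (±)-3-hydroxy-1-(6-methoxy-2,4-bis(methoxymethoxy)-3-{[2-(methoxymethoxy)phenyl]methyl}phenyl)-3-phenylpropan-1-one (not isolated) | COCOc1ccccc1Cc1c(OCOC)cc(OC)c(C(=O)CC(O)c2ccccc2)c1OCOC | intermediate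
15 | (E)-1-(6-methoxy-2,4-bis(methoxymethoxy)-3-{[2-(methoxymethoxy)phenyl]methyl}phenyl)-3-phenylprop-2-en-1-one | COCOc1ccccc1Cc1c(OCOC)cc(OC)c(C(=O)/C=C/c2ccccc2)c1OCOC | intermediate
16 | (E)-1-{2,4-dihydroxy-3-[(2-hydroxyphenyl)methyl]-6-methoxyphenyl}-3-phenylprop-2-en-1-one | COc1cc(O)c(Cc2ccccc2O)c(O)c1C(=O)/C=C/c1ccccc1 | target

**Totals**
Total step count: 8. Longest linear sequence: 8 steps (1 to 16).

**Three steps most likely to fail, each with a fallback**

Step 3 (the crowded carbinol may stall at diol 6 or reduce slowly). The fallback sets out from 2, through its lithio derivative 4 made as in step 2, and comes back at 7. Instead of adding to an aldehyde and deoxygenating, 4 is alkylated directly with commercial 2-(benzyloxy)benzyl bromide in THF with CuI (10 mol%) from −78 °C to rt. This SN2 benzylation gives 2-{[2-(benzyloxy)phenyl]methyl}-5-methoxy-1,3-bis(methoxymethoxy)benzene F1. Hydrogenolysis of F1 (H2, 10% Pd/C, EtOAc, rt) then only has to cleave the benzyl ether and delivers 7.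

Step 6 (the hindered aryllithium 10 may deprotonate the enolisable Weinreb amide instead of adding to it). The fallback sets out from 9, through 10, and comes back at 12. The aryllithium 10 is trapped at −78 °C with acetaldehyde, a much more electrophilic partner, and water quench gives (±)-1-(6-methoxy-2,4-bis(methoxymethoxy)-3-{[2-(methoxymethoxy)phenyl]methyl}phenyl)ethan-1-ol F2. Oxidation of F2 with Dess–Martin periodinane and NaHCO3 in CH2Cl2 at rt gives ketone 12, so the ketone is reached by addition and oxidation instead of acyl substitution.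

Step 8 (acid may close the 2'-hydroxychalcone to the flavanone before all three MOM groups are gone). The fallback sets out from 12 and comes back at 16, with the deprotection moved ahead of the aldol. Ketone 12 is deprotected with HCl in MeOH at 50 °C, where no cyclisation is possible, to give 1-{2,4-dihydroxy-3-[(2-hydroxyphenyl)methyl]-6-methoxyphenyl}ethan-1-one F3. F3 is then condensed with benzaldehyde 13 as its polyanion, using LiN(SiMe3)2 (5 equiv) in THF from −78 °C to rt. The reaction passes through (±)-1-{2,4-dihydroxy-3-[(2-hydroxyphenyl)methyl]-6-methoxyphenyl}-3-hydroxy-3-phenylpropan-1-one F4, which is not isolated and dehydrates in the flask. A cold dilute HCl quench gives 16 directly, with no protecting-group step after the enone exists.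

**Further compounds**
F1 | step 3 | 2-{[2-(benzyloxy)phenyl]methyl}-5-methoxy-1,3-bis(methoxymethoxy)benzene | COCOc1cc(OC)cc(OCOC)c1Cc1ccccc1OCc1ccccc1
F2 | step 6 | (±)-1-(6-methoxy-2,4-bis(methoxymethoxy)-3-{[2-(methoxymethoxy)phenyl]methyl}phenyl)ethan-1-ol | COCOc1ccccc1Cc1c(OCOC)cc(OC)c(C(C)O)c1OCOC
F3 | step 8 | 1-{2,4-dihydroxy-3-[(2-hydroxyphenyl)methyl]-6-methoxyphenyl}ethan-1-one | COc1cc(O)c(Cc2ccccc2O)c(O)c1C(C)=O
F4 | step 8 | (±)-1-{2,4-dihydroxy-3-[(2-hydroxyphenyl)methyl]-6-methoxyphenyl}-3-hydroxy-3-phenylpropan-1-one | COc1cc(O)c(Cc2ccccc2O)c(O)c1C(=O)CC(O)c1ccccc1
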